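**Strategy**

Everything rests on cutting the dimethylpyran of ring B (O1, C2, C3, C4 and both methyls, fused at the adjacent carbons C4a and C8a) back to an aryne spanning C4a/C8a and 3-methylbut-2-enal. In one fluoride-triggered operation the aldehyde C=O adds across the aryne (C8a–O1, C4a–C4), the benzoxete opens, and oxa-6π closure (O1–C2) delivers the complete 2H-chromene beside the C5 carboxyl carbon, with no electrophilic substitution on the arene. The precursor is an ortho-silyl aryl triflate made from gentisic acid, carrying a 5-OMOM group and a tert-butyl ester. The ester is then turned into the aldehyde, which is joined to lithiated MOM-protected 3,5-dimethoxyphenol, oxidised and deprotected.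

Key step: step 5

**Remarks on the chemistry (assumptions)**

- The target has no stereocentre and is achiral, so no step has to control configuration. The stereocentres of the transient oxete 10 and of carbinol 18 are racemic and are erased in the route.
- Ring B is numbered as a 2H-chromene (O1, C2, C3, C4, C4a, C5–C8, C8a). Ring A is the 2-hydroxy-4,6-dimethoxyphenyl group.
- The carboxyl group is carried as its tert-butyl ester. This ester should resist n-BuLi in step 4, and its bulk should add to the steric bias at the neighbouring aryne carbon in step 5.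

**Route**

Step 1
Reactants: 1 2,5-dihydroxybenzoic acid (gentisic acid)
Product: 2 tert-butyl 2,5-dihydroxybenzoate
Conditions: Me2NCH(Ot-Bu)2 (4 equiv), toluene, 80 °C, N2
Reagents that add atoms: N,N-dimethylformamide di-tert-butyl acetal, CN(C)C(OC(C)(C)C)OC(C)(C)C
Why: The carboxylic acid protonates the formamide acetal and the carboxylate captures the tert-butyl group (esterification with a DMF dialkyl acetal), a neutral method that should leave both phenols free.

Step 2
Reactants: 2 tert-butyl 2,5-dihydroxybenzoate
Product: 3 tert-butyl 2-hydroxy-5-(methoxymethoxy)benzoate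
Conditions: MOMCl (1.1 equiv), i-Pr2NEt, CH2Cl2, 0 °C
Reagents that add atoms: chloromethyl methyl ether, COCCl
Why: O-alkylation of a phenol; the 2-hydroxyl is hydrogen-bonded to the ester carbonyl and flanked by it, so the amine base and MOMCl should alkylate only the free 5-hydroxyl.

Step 3
Reactants: 3 tert-butyl 2-hydroxy-5-(methoxymethoxy)benzoate
Product: 4 tert-butyl 3-bromo-2-hydroxy-5-(methoxymethoxy)benzoate
Conditions: NBS (1.05 equiv), i-Pr2NH (10 mol %), CH2Cl2, 0 °C
Reagents that add atoms: N-bromosuccinimide, O=C1CCC(=O)N1Br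
Why: Electrophilic aromatic bromination; the free phenol is the strongest activator and C3 is its only open ortho position (meta to the ester), and the amine-catalysed NBS protocol brominates ortho to OH without free HBr that would endanger the MOM ether and the tert-butyl ester.

Step 4
Reactants: 4 tert-butyl 3-bromo-2-hydroxy-5-(methoxymethoxy)benzoate
Product: 7 tert-butyl 5-(methoxymethoxy)-2-(trifluoromethylsulfonyloxy)-3-(trimethylsilyl)benzoate, via aryl trimethylsilyl ether 5 (not isolated), via lithium phenoxide 6 (not isolated)
Conditions: HMDS, THF, 70 °C, then evaporate; n-BuLi (1.1 equiv), THF, −100 °C; Tf2O (1.2 equiv), −100 → 0 °C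
Reagents that add atoms: hexamethyldisilazane, C[Si](C)(C)N[Si](C)(C)C; trifluoromethanesulfonic anhydride, O=S(=O)(OS(=O)(=O)C(F)(F)F)C(F)(F)F
Why: O-silylation, then bromine–lithium exchange at −100 °C triggers the anionic 1,3 O→C silyl shift (retro-Brook rearrangement) and the resulting lithium phenoxide is triflated in the same flask, the standard one-pot entry to ortho-silyl aryl triflates; exchange is much faster than attack on a tert-butyl ester and the aryllithium is consumed intramolecularly at once.

Step 5
Reactants: 7 tert-butyl 5-(methoxymethoxy)-2-(trifluoromethylsulfonyloxy)-3-(trimethylsilyl)benzoate; 8 3-methylbut-2-enal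
Product: 12 tert-butyl 7-(methoxymethoxy)-2,2-dimethyl-2H-chromene-5-carboxylate, via aryne 9 (not isolated), via benzoxete 10 (not isolated), via ortho-quinone methide 11 (not isolated)
Conditions: CsF (3 equiv), 8 (5 equiv), MeCN, 25 → 50 °C, slow addition of 7
Reagents that add atoms: none
Why: Fluoride attacks silicon and the aryl anion expels triflate to give aryne 9; the aldehyde oxygen of 8 bonds to the aryne carbon remote from the ester (future C8a) and the aryl carbon next to the ester (future C4a) closes on the carbonyl carbon, a formal [2+2] addition giving benzoxete 10. The strained oxete opens by 4π electrocyclic ring opening to the vinylogous ortho-quinone methide 11, whose Z-configured 1-oxatriene closes thermally by disrotatory oxa-6π electrocyclisation (O1–C2); this is the known 2H-chromene synthesis from fluoride-generated arynes and α,β-unsaturated aldehydes. The only ring kept in the product, the pyran, is thus closed by 6π electrocyclisation after a transient four-membered ring. No stereocentre remains, because the oxete carbon of 10 is racemic and becomes sp2 in 11 and C2 carries two methyl groups. The step needs C–O bond formation at the aryne carbon meta to the ester: the inductively withdrawing carboxyl group stabilises the developing aryl anion ortho to itself and the bulky tert-butyl ester shields the adjacent aryne carbon, while the more distant OMOM group should exert almost no bias. Excess enal and slow release of the aryne should suppress aryne–aryne and aryne–quinone-methide side reactions.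

Step 6
Reactants: 12 tert-butyl 7-(methoxymethoxy)-2,2-dimethyl-2H-chromene-5-carboxylate
Product: 13 [7-(methoxymethoxy)-2,2-dimethyl-2H-chromen-5-yl]methanol
Conditions: LiAlH4, THF, 0 °C → rt; aqueous NaOH work-up
Reagents that add atoms: none
Why: Hydride reduction of an ester to the primary alcohol; the aryl MOM ether and the styrene-type chromene double bond are inert to LiAlH4.

Step 7
Reactants: 13 [7-(methoxymethoxy)-2,2-dimethyl-2H-chromen-5-yl]methanol
Product: 14 7-(methoxymethoxy)-2,2-dimethyl-2H-chromene-5-carbaldehyde
Conditions: activated MnO2 (10 equiv), CH2Cl2, rt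
Reagents that add atoms: none
Why: Heterogeneous MnO2 oxidation of a benzylic alcohol stops at the aldehyde and is neutral, so the MOM acetal and the chromene should be untouched.

Step 8
Reactants: 15 3,5-dimethoxyphenol
Product: 16 1,3-dimethoxy-5-(methoxymethoxy)benzene
Conditions: MOMCl, i-Pr2NEt, CH2Cl2, 0 °C → rt
Reagents that add atoms: chloromethyl methyl ether, COCCl
Why: Standard MOM protection of a phenol, which also installs the directing group for the metalation in step 9.

Step 9
Reactants: 16 1,3-dimethoxy-5-(methoxymethoxy)benzene; 14 7-(methoxymethoxy)-2,2-dimethyl-2H-chromene-5-carbaldehyde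
Product: 18 [2,4-dimethoxy-6-(methoxymethoxy)phenyl][7-(methoxymethoxy)-2,2-dimethyl-2H-chromen-5-yl]methanol (racemic), via aryllithium 17 (not isolated)
Conditions: 16 (1.3 equiv), n-BuLi (1.2 equiv), THF, 0 °C; then 14, −78 → 0 °C; H2O quench
Reagents that add atoms: none
Why: Directed ortho-metalation, in which the chelating MOM ether is the stronger director, so the two equivalent positions flanked by OMOM and OMe should be lithiated in preference to the one between the methoxy groups; 1,2-addition of 17 to the aldehyde then gives the diaryl carbinol, whose new stereocentre forms as the racemate and is removed in step 10.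

Step 10
Reactants: 18 [2,4-dimethoxy-6-(methoxymethoxy)phenyl][7-(methoxymethoxy)-2,2-dimethyl-2H-chromen-5-yl]methanol
Product: 19 [2,4-dimethoxy-6-(methoxymethoxy)phenyl][7-(methoxymethoxy)-2,2-dimethyl-2H-chromen-5-yl]methanone
Conditions: Dess–Martin periodinane, pyridine, CH2Cl2, 0 °C → rt
Reagents that add atoms: none
Why: Dess–Martin oxidation of a hindered, electron-rich diaryl carbinol to the ketone under buffered conditions that avoid acid ionisation of the benzhydrol.

Step 11
Reactants: 19 [2,4-dimethoxy-6-(methoxymethoxy)phenyl][7-(methoxymethoxy)-2,2-dimethyl-2H-chromen-5-yl]methanone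
Product: 20 (2-hydroxy-4,6-dimethoxyphenyl)(7-hydroxy-2,2-dimethyl-2H-chromen-5-yl)methanone
Conditions: HCl (3 M), MeOH/THF, 40 °C
Reagents that add atoms: none
Why: Acid-catalysed acetal exchange with methanol removes both aryl MOM ethers while the aryl methyl ethers stay, and the 2,2-dimethylchromene, deactivated by the C5 acyl group, should tolerate dilute methanolic HCl.

**Compound list**

1 | 2,5-dihydroxybenzoic acid (gentisic acid) | O=C(O)c1cc(O)ccc1O | starting material
2 | tert-butyl 2,5-dihydroxybenzoate | CC(C)(C)OC(=O)c1cc(O)ccc1O | intermediate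
3 | tert-butyl 2-hydroxy-5-(methoxymethoxy)benzoate | CC(C)(C)OC(=O)c1cc(OCOC)ccc1O | intermediate
4 | tert-butyl 3-bromo-2-hydroxy-5-(methoxymethoxy)benzoate | CC(C)(C)OC(=O)c1cc(OCOC)cc(Br)c1O | intermediate
5 | tert-butyl 3-bromo-5-(methoxymethoxy)-2-(trimethylsilyloxy)benzoate | CC(C)(C)OC(=O)c1cc(OCOC)cc(Br)c1O[Si](C)(C)C | intermediate
6 | lithium 2-(tert-butoxycarbonyl)-4-(methoxymethoxy)-6-(trimethylsilyl)phenolate | [Li+].[O-]c1c(C(=O)OC(C)(C)C)cc(OCOC)cc1[Si](C)(C)C | intermediate
7 | tert-butyl 5-(methoxymethoxy)-2-(trifluoromethylsulfonyloxy)-3-(trimethylsilyl)benzoate | CC(C)(C)OC(=O)c1cc(OCOC)cc([Si](C)(C)C)c1OS(=O)(=O)C(F)(F)F | intermediate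
8 | 3-methylbut-2-enal | CC(C)=CC=O | starting material
9 | tert-butyl 2,3-didehydro-5-(methoxymethoxy)benzoate (aryne) | CC(C)(C)OC(=O)C1=CC(OCOC)=CC#C1 | intermediate
10 | tert-butyl 4-(methoxymethoxy)-8-(2-methylprop-1-en-1-yl)-7-oxabicyclo[4.2.0]octa-1,3,5-triene-2-carboxylate (benzoxete, racemic) | CC(C)(C)OC(=O)c1cc(OCOC)cc2c1C(C=C(C)C)O2 | intermediate
11 | tert-butyl (6Z)-3-(methoxymethoxy)-6-(3-methylbut-2-en-1-ylidene)-5-oxocyclohexa-1,3-diene-1-carboxylate (ortho-quinone methide) | CC(C)=C\C=C1/C(=O)C=C(OCOC)C=C1C(=O)OC(C)(C)C | intermediate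
12 | tert-butyl 7-(methoxymethoxy)-2,2-dimethyl-2H-chromene-5-carboxylate | CC(C)(C)OC(=O)c1cc(OCOC)cc2c1C=CC(C)(C)O2 | intermediate
13 | [7-(methoxymethoxy)-2,2-dimethyl-2H-chromen-5-yl]methanol | OCc1cc(OCOC)cc2c1C=CC(C)(C)O2 | intermediate
14 | 7-(methoxymethoxy)-2,2-dimethyl-2H-chromene-5-carbaldehyde | O=Cc1cc(OCOC)cc2c1C=CC(C)(C)O2 | intermediate
15 | 3,5-dimethoxyphenol | COc1cc(O)cc(OC)c1 | starting material
16 | 1,3-dimethoxy-5-(methoxymethoxy)benzene | COCOc1cc(OC)cc(OC)c1 | intermediate
17 | [2,4-dimethoxy-6-(methoxymethoxy)phenyl]lithium | [Li]c1c(OC)cc(OC)cc1OCOC | intermediate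
18 | [2,4-dimethoxy-6-(methoxymethoxy)phenyl][7-(methoxymethoxy)-2,2-dimethyl-2H-chromen-5-yl]methanol (racemic) | COCOc1cc(OC)cc(OC)c1C(O)c1cc(OCOC)cc2c1C=CC(C)(C)O2 | intermediate
19 | [2,4-dimethoxy-6-(methoxymethoxy)phenyl][7-(methoxymethoxy)-2,2-dimethyl-2H-chromen-5-yl]methanone | COCOc1cc(OC)cc(OC)c1C(=O)c1cc(OCOC)cc2c1C=CC(C)(C)O2 | intermediate
20 | (2-hydroxy-4,6-dimethoxyphenyl)(7-hydroxy-2,2-dimethyl-2H-chromen-5-yl)methanone | COc1cc(O)c(C(=O)c2cc(O)cc3c2C=CC(C)(C)O3)c(OC)c1 | target

**Step count**

Total: 11 steps. Longest linear sequence: 10 steps (steps 1–7 and 9–11); step 8 is a one-step side branch.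

**Steps most likely to fail**

1. Step 5. The aldehyde oxygen may add to the aryne with poor regioselectivity, giving the chromene with the ester next to O1 as well, or the aryne may be lost to oligomerisation. The fallback replaces the ester by bromine as the directing group, since halogens control additions to 3-haloarynes strongly, and introduces the C5 carbon afterwards. It sets out from 3-methylbut-2-enal 8 and comes back to the route at aldehyde 14.
   - 4-(Methoxymethoxy)phenol F1 (purchased) would be brominated at both positions ortho to the hydroxyl (NBS, cat. i-Pr2NH) to give 2,6-dibromo-4-(methoxymethoxy)phenol F2.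
   - O-silylation, a single bromine–lithium exchange with retro-Brook shift and triflation would give 2-bromo-4-(methoxymethoxy)-6-(trimethylsilyl)phenyl trifluoromethanesulfonate F3.
   - CsF and 8 in MeCN would give 5-bromo-7-(methoxymethoxy)-2,2-dimethyl-2H-chromene F4, with oxygen adding meta to bromine.
   - Bromine–lithium exchange (n-BuLi, THF, −78 °C) and a DMF quench would give 14, so steps 6 and 7 are no longer needed.

2. Step 4. The organolithium may attack the silyl ether or the ester instead of exchanging with bromine, or the hindered phenoxide may be triflated slowly. The fallback makes the carbon–silicon bond by palladium catalysis instead of through a carbanion. It sets out from bromophenol 4 and comes back at triflate 7.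
   - O-benzylation (BnBr, K2CO3, DMF) would give tert-butyl 2-(benzyloxy)-3-bromo-5-(methoxymethoxy)benzoate F5.
   - Pd-catalysed silylation of the aryl bromide with hexamethyldisilane (Pd2(dba)3, 2-(di-tert-butylphosphino)biphenyl, KF, H2O, DMPU, 100 °C) would give tert-butyl 2-(benzyloxy)-5-(methoxymethoxy)-3-(trimethylsilyl)benzoate F6.
   - Hydrogenolysis (H2, Pd/C, EtOAc) would give tert-butyl 2-hydroxy-5-(methoxymethoxy)-3-(trimethylsilyl)benzoate F7.
   - Triflation (Tf2O, pyridine, CH2Cl2, 0 °C) would give 7.

3. Step 9. Metalation may occur in part between the two methoxy groups, or the hindered aryllithium may add sluggishly, leading to an isomeric ketone. The fallback uses a threefold-symmetric nucleophile whose lithiation is unambiguous and reveals the ring A phenol by chelation-controlled demethylation. It sets out from aldehyde 14 and comes back at target 20.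
   - 1,3,5-Trimethoxybenzene F8 would be lithiated (n-BuLi, TMEDA, THF, 0 °C) to (2,4,6-trimethoxyphenyl)lithium F9.
   - Addition of F9 to 14 would give [7-(methoxymethoxy)-2,2-dimethyl-2H-chromen-5-yl](2,4,6-trimethoxyphenyl)methanol F10.
   - Dess–Martin oxidation would give [7-(methoxymethoxy)-2,2-dimethyl-2H-chromen-5-yl](2,4,6-trimethoxyphenyl)methanone F11.
   - BCl3 (CH2Cl2, −78 → 0 °C) would cleave the one methyl ether chelated to the ketone carbonyl (either ortho methoxy gives the same product) together with the MOM ether, giving 20.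

**Further compounds**

F1 | step 5 | 4-(methoxymethoxy)phenol | COCOc1ccc(O)cc1
F2 | step 5 | 2,6-dibromo-4-(methoxymethoxy)phenol | COCOc1cc(Br)c(O)c(Br)c1
F3 | step 5 | 2-bromo-4-(methoxymethoxy)-6-(trimethylsilyl)phenyl trifluoromethanesulfonate | COCOc1cc(Br)c(OS(=O)(=O)C(F)(F)F)c([Si](C)(C)C)c1
F4 | step 5 | 5-bromo-7-(methoxymethoxy)-2,2-dimethyl-2H-chromene | COCOc1cc(Br)c2C=CC(C)(C)Oc2c1
F5 | step 4 | tert-butyl 2-(benzyloxy)-3-bromo-5-(methoxymethoxy)benzoate | CC(C)(C)OC(=O)c1cc(OCOC)cc(Br)c1OCc1ccccc1
F6 | step 4 | tert-butyl 2-(benzyloxy)-5-(methoxymethoxy)-3-(trimethylsilyl)benzoate | CC(C)(C)OC(=O)c1cc(OCOC)cc([Si](C)(C)C)c1OCc1ccccc1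
F7 | step 4 | tert-butyl 2-hydroxy-5-(methoxymethoxy)-3-(trimethylsilyl)benzoate | CC(C)(C)OC(=O)c1cc(OCOC)cc([Si](C)(C)C)c1O
F8 | step 9 | 1,3,5-trimethoxybenzene | COc1cc(OC)cc(OC)c1
F9 | step 9 | (2,4,6-trimethoxyphenyl)lithium | [Li]c1c(OC)cc(OC)cc1OC
F10 | step 9 | [7-(methoxymethoxy)-2,2-dimethyl-2H-chromen-5-yl](2,4,6-trimethoxyphenyl)methanol | COCOc1cc(C(O)c2c(OC)cc(OC)cc2OC)c2C=CC(C)(C)Oc2c1
F11 | step 9 | [7-(methoxymethoxy)-2,2-dimethyl-2H-chromen-5-yl](2,4,6-trimethoxyphenyl)methanone | COCOc1cc(C(=O)c2c(OC)cc(OC)cc2OC)c2C=CC(C)(C)Oc2c1
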